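**Plan**
1. Locants: ring C15(OAc, quaternary)–C1H2–C2H(C16H3)–C3H(OBz)–C4H; enal C5=C6(C17)–C7HO on C4; chain C14H(OAc)–C13H(Me)–C12=C11–C10Me2–C9(=O)–C8H3 on C15.
2. Retrosynthesis cuts C5=C6 (Wittig), C11=C12 (cross-metathesis), C13–C14 (crotylboration), then C1–C15 and C2–C3 together in one (3+2) Michael/Claisen annulation, and last C4–C15 (syn-aldol).
3. Enabling feature: C15 carries oxygen and C14, so C14–C15(O)–C4–C3(O) is a 3-substituted malic acid skeleton. C15 can serve as the enolate carbon of an α-hydroxy-acid acetal and C3 as an acyl carbon, so a vinylphosphonate (C1–C2) can be stitched across them to close the only ring, the cyclopentane.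
4. Forward: aldol → cis-dioxolanone with a Weinreb amide at C3 → annulation to a spiro β-keto phosphonate → HWE with CH2O (C16), C3 reduction, directed hydrogenation → acetal opened to a thioester → aldehyde → crotylboration → cross-metathesis → enal.
5. Stereochemistry: C4 and C15–H from the (R)-benzyloxazolidinone syn-aldol; quaternary C15 by retentive attack anti to the acetal t-Bu; C3 by hydride delivery anti to the C4 substituent; C2 by OH-directed hydrogenation; C14/C13 by (Z)-crotyl-B(Ipc)2; both alkenes E (metathesis, stabilised ylide).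
6. Helpers leave in step 4 (auxiliary), 7 (Weinreb amine), 8 (phosphonate), 11 (pivalaldehyde acetal), 13 (thioester) and 18 (silyl ether).

Key step: step 7

Remark: 1, 3, 6, 12, 25 and 29 are taken as purchasable; the phosphonate-bearing C2 of 15 is an epimer mixture and is written without configuration.

Step 1
Reactants: 1 3-[(tert-butyldiphenylsilyl)oxy]propan-1-ol
Product: 2 3-[(tert-butyldiphenylsilyl)oxy]propanoic acid
Conditions: TEMPO (cat.), PhI(OAc)2, MeCN/H2O, rt
Reagents that add atoms: water, O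
Why: Oxoammonium (TEMPO) oxidation in aqueous MeCN should take the primary alcohol through the aldehyde hydrate to the acid without touching the silyl ether.

Step 2
Reactants: 2 3-[(tert-butyldiphenylsilyl)oxy]propanoic acid; 3 (R)-4-benzyl-1,3-oxazolidin-2-one
Product: 5 (R)-4-benzyl-3-{3-[(tert-butyldiphenylsilyl)oxy]propanoyl}-1,3-oxazolidin-2-one, via mixed pivalic anhydride 4 (not isolated)
Conditions: t-BuCOCl, Et3N, THF, −20 °C; then 3, LiCl, −20 °C → rt
Reagents that add atoms: pivaloyl chloride, CC(C)(C)C(Cl)=O (its atoms stay in 4 only)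
Why: Mixed-anhydride N-acylation of the oxazolidinone (LiCl/Et3N variant) should give the imide without a strong base that could eliminate the β-silyloxy group.

Step 3
Reactants: 5 (R)-4-benzyl-3-{3-[(tert-butyldiphenylsilyl)oxy]propanoyl}-1,3-oxazolidin-2-one; 6 ethyl glyoxylate
Product: 8 ethyl (2R,3R)-4-[(4R)-4-benzyl-2-oxo-1,3-oxazolidin-3-yl]-3-{[(tert-butyldiphenylsilyl)oxy]methyl}-2-hydroxy-4-oxobutanoate, via (Z)-boron enolate 7 (not isolated)
Conditions: Bu2BOTf, Et3N, CH2Cl2, −78 → 0 °C; freshly distilled 6, −78 → 0 °C; then pH 7 buffer, MeOH, H2O2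
Reagents that add atoms: none
Why: Evans syn-aldol reaction, in which the (Z)-boron enolate adds to the glyoxylate aldehyde through a Zimmerman–Traxler chair on the face away from the auxiliary benzyl group; this should set C4 and C15 with the 2,3-syn relationship that later places C5 cis to O15 on the ring.

Step 4
Reactants: 8 ethyl (2R,3R)-4-[(4R)-4-benzyl-2-oxo-1,3-oxazolidin-3-yl]-3-{[(tert-butyldiphenylsilyl)oxy]methyl}-2-hydroxy-4-oxobutanoate
Product: 9 (2R,3R)-2-{[(tert-butyldiphenylsilyl)oxy]methyl}-3-hydroxybutanedioic acid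
Conditions: LiOH, H2O2, THF/H2O, 0 °C → rt; Na2SO3; HCl to pH 2
Reagents that add atoms: hydrogen peroxide, OO; lithium hydroxide, [Li+].[OH-]
Why: Hydroperoxide cleavage of the imide at the exocyclic carbonyl and saponification of the activated α-hydroxy ester should free both acids in one hydrolysis and return the auxiliary without epimerisation.

Step 5
Reactants: 9 (2R,3R)-2-{[(tert-butyldiphenylsilyl)oxy]methyl}-3-hydroxybutanedioic acid
Product: 10 (2R)-2-[(2R,4R)-2-tert-butyl-5-oxo-1,3-dioxolan-4-yl]-3-[(tert-butyldiphenylsilyl)oxy]propanoic acid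
Conditions: t-BuCHO, TsOH·H2O (cat.), H2SO4 (cat.), pentane, reflux, Dean–Stark; cis isomer purified
Reagents that add atoms: pivalaldehyde, CC(C)(C)C=O
Why: Acid-catalysed acetalisation of the α-hydroxy acid with pivalaldehyde should give the five-membered dioxolanone in preference to the six-membered one, with the cis isomer (t-Bu cis to the C4 side chain) as the thermodynamic product; the new acetal centre stores the C15 configuration (self-regeneration of stereocentres).

Step 6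
Reactants: 10 (2R)-2-[(2R,4R)-2-tert-butyl-5-oxo-1,3-dioxolan-4-yl]-3-[(tert-butyldiphenylsilyl)oxy]propanoic acid
Product: 11 (2R)-2-[(2R,4R)-2-tert-butyl-5-oxo-1,3-dioxolan-4-yl]-3-[(tert-butyldiphenylsilyl)oxy]-N-methoxy-N-methylpropanamide
Conditions: MeNHOMe·HCl, EDC·HCl, HOBt (cat.), N-methylmorpholine, CH2Cl2, 0 °C
Reagents that add atoms: N,O-dimethylhydroxylamine hydrochloride, CNOC.Cl
Why: Carbodiimide amide coupling should turn the free acid into a Weinreb amide, an acyl acceptor whose α-proton (C4–H) is much less acidic than the dioxolanone α-proton and whose tetrahedral adduct is stable.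

Step 7
Reactants: 11 (2R)-2-[(2R,4R)-2-tert-butyl-5-oxo-1,3-dioxolan-4-yl]-3-[(tert-butyldiphenylsilyl)oxy]-N-methoxy-N-methylpropanamide; 12 diethyl vinylphosphonate
Product: 15 diethyl [(2R,5R,6R)-2-tert-butyl-6-{[(tert-butyldiphenylsilyl)oxy]methyl}-4,7-dioxo-1,3-dioxaspiro[4.4]nonan-8-yl]phosphonate (C8 epimers), via lithium enolate 13 (not isolated), via lithiated Michael adduct 14 (not isolated)
Conditions: LiN(SiMe3)2 (1.05 equiv), THF/DMPU, −78 °C; 12, −78 → −20 °C; then 0 °C; aq NH4Cl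
Reagents that add atoms: none
Why: LiN(SiMe3)2 should remove the dioxolanone α-proton at C15 to give enolate 13, which adds in conjugate fashion to vinylphosphonate 12 and forms C1–C15; the resulting α-lithio phosphonate 14 then acylates on the Weinreb amide carbon C3 and forms C2–C3, the chelated tetrahedral adduct releasing the ketone on work-up. The closest known reaction type is the Michael-initiated ring closure (tandem Michael/Dieckmann–Claisen (3+2) annulation), run here on a pivalaldehyde-acetal dioxolanone enolate. The one ring that closes, the cyclopentanone C15–C1–C2–C3–C4, does so by 5-exo-trig attack of the C2 carbanion on the amide carbonyl. C15 is controlled by the acetal stereocentre, since the acceptor should approach the enolate face anti to the t-Bu group (overall retention); C4 is untouched, and the C2 centre is uncontrolled but becomes sp2 in step 8. The step needs deprotonation at C15 and not at C4, and acylation at C3 and not at the lactone carbon C14; the acidity gap between the acylal lactone and the tertiary amide, and the four-membered ring that attack on C14 would require, should secure both.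

Step 8
Reactants: 15 diethyl [(2R,5R,6R)-2-tert-butyl-6-{[(tert-butyldiphenylsilyl)oxy]methyl}-4,7-dioxo-1,3-dioxaspiro[4.4]nonan-8-yl]phosphonate
Product: 16 (2R,5R,6R)-2-tert-butyl-6-{[(tert-butyldiphenylsilyl)oxy]methyl}-8-methylidene-1,3-dioxaspiro[4.4]nonane-4,7-dione
Conditions: (HCHO)n, K2CO3, THF, rt → 40 °C; used at once
Reagents that add atoms: formaldehyde (as paraformaldehyde), C=O
Why: Horner–Wadsworth–Emmons olefination of the β-keto phosphonate with formaldehyde should remove the phosphonate helper and install C16 as an exocyclic methylene (α-methylene ketone synthesis).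

Step 9
Reactants: 16 (2R,5R,6R)-2-tert-butyl-6-{[(tert-butyldiphenylsilyl)oxy]methyl}-8-methylidene-1,3-dioxaspiro[4.4]nonane-4,7-dione
Product: 17 (2R,5R,6S,7R)-2-tert-butyl-6-{[(tert-butyldiphenylsilyl)oxy]methyl}-7-hydroxy-8-methylidene-1,3-dioxaspiro[4.4]nonan-4-one
Conditions: 9-BBN (1.1 equiv), THF, 0 °C; then HOCH2CH2NH2
Reagents that add atoms: none
Why: 9-BBN reduces conjugated enones 1,2-selectively and spares lactones, and the bulky borane should deliver hydride to the C3 carbonyl face opposite the adjacent C4 CH2OSi group (steric approach control), which gives the C3 hydroxyl cis to C5 and O15.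

Step 10
Reactants: 17 (2R,5R,6S,7R)-2-tert-butyl-6-{[(tert-butyldiphenylsilyl)oxy]methyl}-7-hydroxy-8-methylidene-1,3-dioxaspiro[4.4]nonan-4-one
Product: 18 (2R,5R,6S,7S,8R)-2-tert-butyl-6-{[(tert-butyldiphenylsilyl)oxy]methyl}-7-hydroxy-8-methyl-1,3-dioxaspiro[4.4]nonan-4-one
Conditions: H2 (1 atm), [Ir(cod)(PCy3)(py)]PF6 (5 mol %), CH2Cl2, rt
Reagents that add atoms: none
Why: Hydroxyl-directed homogeneous hydrogenation should add H2 to the exocyclic alkene from the face of the allylic C3–OH, so the C16 methyl ends trans to O3.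

Step 11
Reactants: 18 (2R,5R,6S,7S,8R)-2-tert-butyl-6-{[(tert-butyldiphenylsilyl)oxy]methyl}-7-hydroxy-8-methyl-1,3-dioxaspiro[4.4]nonan-4-one
Product: 19 S-ethyl (1R,2S,3S,4R)-2-{[(tert-butyldiphenylsilyl)oxy]methyl}-1,3-dihydroxy-4-methylcyclopentane-1-carbothioate
Conditions: AlMe3, EtSH, CH2Cl2, 0 °C → rt; Rochelle salt work-up
Reagents that add atoms: ethanethiol, CCS
Why: Aluminium thiolate thiolysis of the acylal-type lactone should give the thioester, the hemiacetal collapsing to pivalaldehyde and the free tertiary C15 alcohol.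

Step 12
Reactants: 19 S-ethyl (1R,2S,3S,4R)-2-{[(tert-butyldiphenylsilyl)oxy]methyl}-1,3-dihydroxy-4-methylcyclopentane-1-carbothioate
Product: 21 S-ethyl (1R,2S,3S,4R)-1-(acetyloxy)-3-(benzoyloxy)-2-{[(tert-butyldiphenylsilyl)oxy]methyl}-4-methylcyclopentane-1-carbothioate, via monobenzoate 20 (not isolated)
Conditions: BzCl, pyridine, DMAP (cat.), CH2Cl2, 0 °C → rt; then Ac2O, Et3N, DMAP, 45 °C
Reagents that add atoms: benzoyl chloride, O=C(Cl)c1ccccc1; acetic anhydride, CC(=O)OC(C)=O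
Why: Acyl chloride esterification should take the secondary C3–OH and leave the tertiary C15–OH, after which forcing DMAP-catalysed acetylation in the same flask esterifies the tertiary alcohol, so the two different esters are placed without protecting groups.

Step 13
Reactants: 21 S-ethyl (1R,2S,3S,4R)-1-(acetyloxy)-3-(benzoyloxy)-2-{[(tert-butyldiphenylsilyl)oxy]methyl}-4-methylcyclopentane-1-carbothioate
Product: 22 (1R,2S,3S,4R)-1-(acetyloxy)-3-(benzoyloxy)-2-{[(tert-butyldiphenylsilyl)oxy]methyl}-4-methylcyclopentane-1-carbaldehyde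
Conditions: Et3SiH, 10% Pd/C, acetone, rt
Reagents that add atoms: none
Why: Fukuyama reduction should convert the thioester into the aldehyde under neutral conditions that leave acetate, benzoate and silyl ether intact.

Step 14
Reactants: 22 (1R,2S,3S,4R)-1-(acetyloxy)-3-(benzoyloxy)-2-{[(tert-butyldiphenylsilyl)oxy]methyl}-4-methylcyclopentane-1-carbaldehyde
Product: 23 (1R,2S)-1-[(1R,2S,3S,4R)-1-(acetyloxy)-3-(benzoyloxy)-2-{[(tert-butyldiphenylsilyl)oxy]methyl}-4-methylcyclopentyl]-2-methylbut-3-en-1-ol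
Conditions: cis-2-butene, KOt-Bu, n-BuLi, THF, −78 → −45 °C; (+)-Ipc2BOMe, −78 °C; BF3·OEt2; 22, −78 °C; then NaBO3·4H2O, THF/H2O, rt
Reagents that add atoms: cis-2-butene, C/C=C\C
Why: Brown (Z)-crotylboration through a closed chair transition state should give the 13,14-syn homoallylic alcohol, the reagent from (+)-Ipc2BOMe (from (−)-α-pinene) selecting the aldehyde face that gives 14R,13S (reagent control).

Step 15
Reactants: 23 (1R,2S)-1-[(1R,2S,3S,4R)-1-(acetyloxy)-3-(benzoyloxy)-2-{[(tert-butyldiphenylsilyl)oxy]methyl}-4-methylcyclopentyl]-2-methylbut-3-en-1-ol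
Product: 24 (1R,2S)-1-[(1R,2S,3S,4R)-1-(acetyloxy)-3-(benzoyloxy)-2-{[(tert-butyldiphenylsilyl)oxy]methyl}-4-methylcyclopentyl]-2-methylbut-3-en-1-yl acetate
Conditions: Ac2O, pyridine, DMAP, CH2Cl2, rt → 40 °C
Reagents that add atoms: acetic anhydride, CC(=O)OC(C)=O
Why: DMAP-catalysed acetylation of the C14 hydroxyl should give the diacetate, and any acetate that migrated from O15 to O14 in step 14 converges to the same product under these conditions.

Step 16
Reactants: 25 2,2-dimethylbut-3-enoic acid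
Product: 26 3,3-dimethylpent-4-en-2-one
Conditions: MeLi (2.2 equiv), Et2O, 0 °C → rt; inverse quench into aq HCl
Reagents that add atoms: methyllithium, [Li]C
Why: Addition of two equivalents of MeLi to a carboxylic acid gives the methyl ketone after hydrolysis of the geminal dialkoxide (acid to methyl ketone conversion).

Step 17
Reactants: 24 (1R,2S)-1-[(1R,2S,3S,4R)-1-(acetyloxy)-3-(benzoyloxy)-2-{[(tert-butyldiphenylsilyl)oxy]methyl}-4-methylcyclopentyl]-2-methylbut-3-en-1-yl acetate; 26 3,3-dimethylpent-4-en-2-one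
Product: 27 (1R,2S,3E)-1-[(1R,2S,3S,4R)-1-(acetyloxy)-3-(benzoyloxy)-2-{[(tert-butyldiphenylsilyl)oxy]methyl}-4-methylcyclopentyl]-2,5,5-trimethyl-6-oxohept-3-en-1-yl acetate
Conditions: 26 (5 equiv), second-generation Hoveyda–Grubbs catalyst RuCl2(H2IMes)(=CH-C6H4-2-Oi-Pr) (10 mol %), toluene, 60 °C
Reagents that add atoms: none
Why: Olefin cross-metathesis between the monosubstituted alkene of 24 and the quaternary-allylic alkene of 26 (used in excess, as it should not homodimerise) should give only the E disubstituted alkene for steric reasons.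

Step 18
Reactants: 27 (1R,2S,3E)-1-[(1R,2S,3S,4R)-1-(acetyloxy)-3-(benzoyloxy)-2-{[(tert-butyldiphenylsilyl)oxy]methyl}-4-methylcyclopentyl]-2,5,5-trimethyl-6-oxohept-3-en-1-yl acetate
Product: 28 (1R,2S,3E)-1-[(1R,2S,3S,4R)-1-(acetyloxy)-3-(benzoyloxy)-2-(hydroxymethyl)-4-methylcyclopentyl]-2,5,5-trimethyl-6-oxohept-3-en-1-yl acetate
Conditions: HF·pyridine, pyridine/THF, 0 °C → rt
Reagents that add atoms: none
Why: Fluoride cleavage of the primary silyl ether with buffered HF·pyridine should be acidic enough to suppress acyl migration to the freed primary alcohol.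

Step 19
Reactants: 28 (1R,2S,3E)-1-[(1R,2S,3S,4R)-1-(acetyloxy)-3-(benzoyloxy)-2-(hydroxymethyl)-4-methylcyclopentyl]-2,5,5-trimethyl-6-oxohept-3-en-1-yl acetate; 29 2-(triphenylphosphoranylidene)propanal
Product: 31 (1R,2S,3E)-1-{(1R,2S,3S,4R)-1-(acetyloxy)-3-(benzoyloxy)-4-methyl-2-[(1E)-2-methyl-3-oxoprop-1-en-1-yl]cyclopentyl}-2,5,5-trimethyl-6-oxohept-3-en-1-yl acetate (CNP0489076.1), via aldehyde 30 (not isolated)
Conditions: Dess–Martin periodinane, NaHCO3, CH2Cl2, 0 °C → rt; filtration; then 29, toluene, 70 °C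
Reagents that add atoms: none
Why: Dess–Martin oxidation gives the C5 aldehyde, which is taken directly into a Wittig olefination with the formyl-stabilised ylide; this ylide should react only with the aldehyde (not the hindered ketone) and give the E trisubstituted enal.

**Compound list**
1 | 3-[(tert-butyldiphenylsilyl)oxy]propan-1-ol | OCCCO[Si](c1ccccc1)(c1ccccc1)C(C)(C)C | starting material
2 | 3-[(tert-butyldiphenylsilyl)oxy]propanoic acid | OC(=O)CCO[Si](c1ccccc1)(c1ccccc1)C(C)(C)C | intermediate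
3 | (R)-4-benzyl-1,3-oxazolidin-2-one | O=C1N[C@H](Cc2ccccc2)CO1 | starting material
4 | 3-[(tert-butyldiphenylsilyl)oxy]propanoic pivalic anhydride | CC(C)(C)C(=O)OC(=O)CCO[Si](c1ccccc1)(c1ccccc1)C(C)(C)C | intermediate (not isolated)
5 | (R)-4-benzyl-3-{3-[(tert-butyldiphenylsilyl)oxy]propanoyl}-1,3-oxazolidin-2-one | O=C(CCO[Si](c1ccccc1)(c1ccccc1)C(C)(C)C)N1[C@H](Cc2ccccc2)COC1=O | intermediate
6 | ethyl glyoxylate | CCOC(=O)C=O | starting material
7 | (Z)-dibutylboron enolate of 5 | CCCCB(CCCC)O/C(=C\CO[Si](c1ccccc1)(c1ccccc1)C(C)(C)C)N1[C@H](Cc2ccccc2)COC1=O | intermediate (not isolated)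
8 | ethyl (2R,3R)-4-[(4R)-4-benzyl-2-oxo-1,3-oxazolidin-3-yl]-3-{[(tert-butyldiphenylsilyl)oxy]methyl}-2-hydroxy-4-oxobutanoate | CCOC(=O)[C@H](O)[C@@H](CO[Si](c1ccccc1)(c1ccccc1)C(C)(C)C)C(=O)N1[C@H](Cc2ccccc2)COC1=O | intermediate
9 | (2R,3R)-2-{[(tert-butyldiphenylsilyl)oxy]methyl}-3-hydroxybutanedioic acid | OC(=O)[C@H](O)[C@@H](CO[Si](c1ccccc1)(c1ccccc1)C(C)(C)C)C(O)=O | intermediate
10 | (2R)-2-[(2R,4R)-2-tert-butyl-5-oxo-1,3-dioxolan-4-yl]-3-[(tert-butyldiphenylsilyl)oxy]propanoic acid | CC(C)(C)[C@H]1OC(=O)[C@H](O1)[C@@H](CO[Si](c2ccccc2)(c2ccccc2)C(C)(C)C)C(O)=O | intermediate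
11 | (2R)-2-[(2R,4R)-2-tert-butyl-5-oxo-1,3-dioxolan-4-yl]-3-[(tert-butyldiphenylsilyl)oxy]-N-methoxy-N-methylpropanamide | CC(C)(C)[C@H]1OC(=O)[C@H](O1)[C@@H](CO[Si](c2ccccc2)(c2ccccc2)C(C)(C)C)C(=O)N(C)OC | intermediate
12 | diethyl vinylphosphonate | C=CP(=O)(OCC)OCC | starting material
13 | lithium enolate of 11 (C15=C14 enolate) | CC(C)(C)[C@H]1OC(O[Li])=C(O1)[C@@H](CO[Si](c2ccccc2)(c2ccccc2)C(C)(C)C)C(=O)N(C)OC | intermediate (not isolated)
14 | α-lithio phosphonate Michael adduct of 13 and 12 | CC(C)(C)[C@H]1OC(=O)[C@@](O1)(CC([Li])P(=O)(OCC)OCC)[C@@H](CO[Si](c2ccccc2)(c2ccccc2)C(C)(C)C)C(=O)N(C)OC | intermediate (not isolated)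
15 | diethyl [(2R,5R,6R)-2-tert-butyl-6-{[(tert-butyldiphenylsilyl)oxy]methyl}-4,7-dioxo-1,3-dioxaspiro[4.4]nonan-8-yl]phosphonate (C8 epimers) | CC(C)(C)[C@H]1OC(=O)[C@@]2(O1)CC(P(=O)(OCC)OCC)C(=O)[C@@H]2CO[Si](c3ccccc3)(c3ccccc3)C(C)(C)C | intermediate
16 | (2R,5R,6R)-2-tert-butyl-6-{[(tert-butyldiphenylsilyl)oxy]methyl}-8-methylidene-1,3-dioxaspiro[4.4]nonane-4,7-dione | CC(C)(C)[C@H]1OC(=O)[C@@]2(O1)CC(=C)C(=O)[C@@H]2CO[Si](c3ccccc3)(c3ccccc3)C(C)(C)C | intermediate
17 | (2R,5R,6S,7R)-2-tert-butyl-6-{[(tert-butyldiphenylsilyl)oxy]methyl}-7-hydroxy-8-methylidene-1,3-dioxaspiro[4.4]nonan-4-one | CC(C)(C)[C@H]1OC(=O)[C@@]2(O1)CC(=C)[C@H](O)[C@@H]2CO[Si](c3ccccc3)(c3ccccc3)C(C)(C)C | intermediate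
18 | (2R,5R,6S,7S,8R)-2-tert-butyl-6-{[(tert-butyldiphenylsilyl)oxy]methyl}-7-hydroxy-8-methyl-1,3-dioxaspiro[4.4]nonan-4-one | CC(C)(C)[C@H]1OC(=O)[C@@]2(O1)C[C@@H](C)[C@H](O)[C@@H]2CO[Si](c3ccccc3)(c3ccccc3)C(C)(C)C | intermediate
19 | S-ethyl (1R,2S,3S,4R)-2-{[(tert-butyldiphenylsilyl)oxy]methyl}-1,3-dihydroxy-4-methylcyclopentane-1-carbothioate | CCSC(=O)[C@@]1(O)C[C@@H](C)[C@H](O)[C@@H]1CO[Si](c2ccccc2)(c2ccccc2)C(C)(C)C | intermediate
20 | S-ethyl (1R,2S,3S,4R)-3-(benzoyloxy)-2-{[(tert-butyldiphenylsilyl)oxy]methyl}-1-hydroxy-4-methylcyclopentane-1-carbothioate | CCSC(=O)[C@@]1(O)C[C@@H](C)[C@H](OC(=O)c2ccccc2)[C@@H]1CO[Si](c3ccccc3)(c3ccccc3)C(C)(C)C | intermediate (not isolated)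
21 | S-ethyl (1R,2S,3S,4R)-1-(acetyloxy)-3-(benzoyloxy)-2-{[(tert-butyldiphenylsilyl)oxy]methyl}-4-methylcyclopentane-1-carbothioate | CCSC(=O)[C@@]1(OC(C)=O)C[C@@H](C)[C@H](OC(=O)c2ccccc2)[C@@H]1CO[Si](c3ccccc3)(c3ccccc3)C(C)(C)C | intermediate
22 | (1R,2S,3S,4R)-1-(acetyloxy)-3-(benzoyloxy)-2-{[(tert-butyldiphenylsilyl)oxy]methyl}-4-methylcyclopentane-1-carbaldehyde | O=C[C@@]1(OC(C)=O)C[C@@H](C)[C@H](OC(=O)c2ccccc2)[C@@H]1CO[Si](c3ccccc3)(c3ccccc3)C(C)(C)C | intermediate
23 | (1R,2S)-1-[(1R,2S,3S,4R)-1-(acetyloxy)-3-(benzoyloxy)-2-{[(tert-butyldiphenylsilyl)oxy]methyl}-4-methylcyclopentyl]-2-methylbut-3-en-1-ol | O[C@H]([C@@H](C)C=C)[C@@]1(OC(C)=O)C[C@@H](C)[C@H](OC(=O)c2ccccc2)[C@@H]1CO[Si](c3ccccc3)(c3ccccc3)C(C)(C)C | intermediate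
24 | (1R,2S)-1-[(1R,2S,3S,4R)-1-(acetyloxy)-3-(benzoyloxy)-2-{[(tert-butyldiphenylsilyl)oxy]methyl}-4-methylcyclopentyl]-2-methylbut-3-en-1-yl acetate | CC(=O)O[C@H]([C@@H](C)C=C)[C@@]1(OC(C)=O)C[C@@H](C)[C@H](OC(=O)c2ccccc2)[C@@H]1CO[Si](c3ccccc3)(c3ccccc3)C(C)(C)C | intermediate
25 | 2,2-dimethylbut-3-enoic acid | C=CC(C)(C)C(O)=O | starting material
26 | 3,3-dimethylpent-4-en-2-one | C=CC(C)(C)C(C)=O | intermediate
27 | (1R,2S,3E)-1-[(1R,2S,3S,4R)-1-(acetyloxy)-3-(benzoyloxy)-2-{[(tert-butyldiphenylsilyl)oxy]methyl}-4-methylcyclopentyl]-2,5,5-trimethyl-6-oxohept-3-en-1-yl acetate | CC(=O)O[C@H]([C@@H](C)/C=C/C(C)(C)C(C)=O)[C@@]1(OC(C)=O)C[C@@H](C)[C@H](OC(=O)c2ccccc2)[C@@H]1CO[Si](c3ccccc3)(c3ccccc3)C(C)(C)C | intermediate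
28 | (1R,2S,3E)-1-[(1R,2S,3S,4R)-1-(acetyloxy)-3-(benzoyloxy)-2-(hydroxymethyl)-4-methylcyclopentyl]-2,5,5-trimethyl-6-oxohept-3-en-1-yl acetate | CC(=O)O[C@H]([C@@H](C)/C=C/C(C)(C)C(C)=O)[C@@]1(OC(C)=O)C[C@@H](C)[C@H](OC(=O)c2ccccc2)[C@@H]1CO | intermediate
29 | 2-(triphenylphosphoranylidene)propanal | CC(C=O)=P(c1ccccc1)(c1ccccc1)c1ccccc1 | starting material
30 | (1R,2S,3E)-1-[(1R,2S,3S,4R)-1-(acetyloxy)-3-(benzoyloxy)-2-formyl-4-methylcyclopentyl]-2,5,5-trimethyl-6-oxohept-3-en-1-yl acetate | CC(=O)O[C@H]([C@@H](C)/C=C/C(C)(C)C(C)=O)[C@@]1(OC(C)=O)C[C@@H](C)[C@H](OC(=O)c2ccccc2)[C@@H]1C=O | intermediate (not isolated)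
31 | (1R,2S,3E)-1-{(1R,2S,3S,4R)-1-(acetyloxy)-3-(benzoyloxy)-4-methyl-2-[(1E)-2-methyl-3-oxoprop-1-en-1-yl]cyclopentyl}-2,5,5-trimethyl-6-oxohept-3-en-1-yl acetate (CNP0489076.1) | CC(=O)O[C@H]([C@@H](C)/C=C/C(C)(C)C(C)=O)[C@@]1(OC(C)=O)C[C@@H](C)[C@H](OC(=O)c2ccccc2)[C@@H]1/C=C(\C)C=O | target

**Step count and risks**
Total step count: 19. Longest linear sequence: 18 (steps 1–15 and 17–19; step 16 is a one-step side branch).

Steps most likely to fail:

Step 7. The base may deprotonate C4 instead of C15, which would be followed by β-elimination of the acetal oxygen. The conjugate addition to the vinylphosphonate may also be slow enough for the dioxolanone enolate to fragment before it is trapped. The fallback forms the two bonds one at a time. It sets out from 11: LiN(SiMe3)2 at −78 °C and 2,3-dibromopropene (enolate alkylation anti to t-Bu) give the 2-bromoallyl dioxolanone Weinreb amide F1. Cp2Zr(H)Cl then reduces the Weinreb amide to the aldehyde F2. An intramolecular Nozaki–Hiyama–Kishi reaction (CrCl2, catalytic NiCl2, DMF) closes C2–C3 to the methylenecyclopentanol F3 (either C3 epimer). Dess–Martin oxidation of F3 comes back to the route at 16.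

Step 17. Turnover between two hindered alkenes (an α-branched terminal alkene and a quaternary-allylic one) may be unproductive, leaving starting alkene and decomposed catalyst. The fallback builds the alkene by olefination and sets out from 24. Ozonolysis (O3, CH2Cl2, −78 °C; PPh3) gives the C12 aldehyde F4. In parallel, commercial 4-hydroxy-3,3-dimethylbutan-2-one is ketalised with ethylene glycol to the alcohol F5. Mitsunobu reaction with 1-phenyl-1H-tetrazole-5-thiol converts it to the sulfide F6, and oxidation ((NH4)6Mo7O24, H2O2) gives the sulfone F7. Julia–Kocienski olefination (KN(SiMe3)2, DME, −60 °C, then F4) gives the E-alkene ketal F8. Ketal hydrolysis (PPTS, wet acetone) comes back to the route at 27.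

Step 19. During the thermal Wittig reaction the β-acyloxy aldehyde may lose benzoate or acetate by β-elimination, or epimerise at C4, before the weakly nucleophilic ylide reacts. The fallback avoids base at the aldehyde stage and sets out from aldehyde 30 (made from 28 as before). A Mukaiyama aldol addition of 1-(trimethylsilyloxy)prop-1-ene (BF3·OEt2, CH2Cl2, −78 °C) gives the β-hydroxy aldehyde F9. MsCl and Et3N convert it to the mesylate F10, which eliminates in the same flask to the E-enal and comes back to the route at 31.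

Further compounds
F1 | step 7 | 2-bromoallyl dioxolanone Weinreb amide (C15 quaternary, 2-bromoprop-2-enyl anti to t-Bu) | CC(C)(C)[C@H]1OC(=O)[C@@](O1)(CC(Br)=C)[C@@H](CO[Si](c2ccccc2)(c2ccccc2)C(C)(C)C)C(=O)N(C)OC
F2 | step 7 | 2-bromoallyl dioxolanone aldehyde (C3 aldehyde) | CC(C)(C)[C@H]1OC(=O)[C@@](O1)(CC(Br)=C)[C@@H](CO[Si](c2ccccc2)(c2ccccc2)C(C)(C)C)C=O
F3 | step 7 | spiro methylenecyclopentanol (C3 epimer mixture of 17) | CC(C)(C)[C@H]1OC(=O)[C@@]2(O1)CC(=C)C(O)[C@@H]2CO[Si](c3ccccc3)(c3ccccc3)C(C)(C)C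
F4 | step 17 | C12 aldehyde from ozonolysis of 24 | CC(=O)O[C@H]([C@@H](C)C=O)[C@@]1(OC(C)=O)C[C@@H](C)[C@H](OC(=O)c2ccccc2)[C@@H]1CO[Si](c3ccccc3)(c3ccccc3)C(C)(C)C
F5 | step 17 | 2-methyl-2-(2-methyl-1,3-dioxolan-2-yl)propan-1-ol | CC1(OCCO1)C(C)(C)CO
F6 | step 17 | 5-{[2-methyl-2-(2-methyl-1,3-dioxolan-2-yl)propyl]sulfanyl}-1-phenyl-1H-tetrazole | CC1(OCCO1)C(C)(C)CSc1nnnn1-c1ccccc1
F7 | step 17 | 5-{[2-methyl-2-(2-methyl-1,3-dioxolan-2-yl)propyl]sulfonyl}-1-phenyl-1H-tetrazole | CC1(OCCO1)C(C)(C)CS(=O)(=O)c1nnnn1-c1ccccc1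
F8 | step 17 | ethylene ketal of 27 at C9 | CC(=O)O[C@H]([C@@H](C)/C=C/C(C)(C)C1(C)OCCO1)[C@@]1(OC(C)=O)C[C@@H](C)[C@H](OC(=O)c2ccccc2)[C@@H]1CO[Si](c3ccccc3)(c3ccccc3)C(C)(C)C
F9 | step 19 | β-hydroxy aldehyde from aldol addition to 30 (C5 and C6 epimers) | CC(=O)O[C@H]([C@@H](C)/C=C/C(C)(C)C(C)=O)[C@@]1(OC(C)=O)C[C@@H](C)[C@H](OC(=O)c2ccccc2)[C@@H]1C(O)C(C)C=O
F10 | step 19 | mesylate of F9 | CC(=O)O[C@H]([C@@H](C)/C=C/C(C)(C)C(C)=O)[C@@]1(OC(C)=O)C[C@@H](C)[C@H](OC(=O)c2ccccc2)[C@@H]1C(OS(C)(=O)=O)C(C)C=O
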